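Divide the Z charged by the J charged, counting one L per Z: for these set-ups that gives 60.0%, the ceiling, which is the rule of thumb for the yield on J when Z is the limiting reagent.

| flask | J | Z | E | remark | time |
|---|---|---|---|---|---|
| zeta | 2 M | 1.2 M | 84 mM | run made earlier |  |
| beta | 2.8 M | 1.2 M | 84 mM | run made earlier |  |
| east | 2.0 M | 1.20 M | 84 mM | a closed flask charged with all of it at once and left for 4.0 h | 4.0 h |
| south-west | 2.0 M | 1.20 M | 84 mM | a single well-mixed tank run continuously and read at steady state, 12.0 h in it on average |  |
| north-west | 2.0 M | 1.20 M (fed, over 3.20 h) | 84 mM | all but Z at the start; Z goes in evenly over 3.20 h, the run ends at 4.0 h | 4.0 h |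
| north-east | 2.0 M | 1.20 M | 84 mM | a single well-mixed tank run continuously and read at steady state, 4.0 h in it on average |  |

| run | time / h | L / % | J / % |
|---|---|---|---|
| zeta | 0.200 | 60.7 | 38.7 |
| zeta | 0.417 | 60.3 | 40.1 |
| zeta | 1.00 | 58.8 | 38.1 |
| zeta | 2.50 | 59.6 | 32.9 |
| beta | 0.417 | 42.9 | 52.6 |
| beta | 1.00 | 41.3 | 48.4 |
| beta | 2.00 | 44.0 | 45.2 |
| beta | 3.00 | 41.6 | 39.3 |

(each reading ± 1 percentage point)

- the stated concentrations are those of everything mixed, before any reaction; amounts are the same in each set-up
- the feed brings no volume worth counting
- the earlier runs were made in a closed, stirred flask

- the set-up with the highest amount of L at the outlet or at the end, in percent of the J put in ("none" if the first two lie within 2 percentage points) (east / south-west / north-west / north-east / none)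
- amount of L at the outlet or at the end, in percent of the J put in, east
- amount of L at the outlet or at the end, in percent of the J put in, south-west
- amount of L at the outlet or at the end, in percent of the J put in, north-west
- amount of L at the outlet or at the end, in percent of the J put in, north-east

The rule reads well on the earlier runs. The zeta run shows L at 60.7% at its first reading, and the beta run shows 42.9% at its first reading, where the same quotient gives 42.9%. In the zeta run L then stays flat while J falls from 38.7% to 32.9%, so a second loss of J runs beside the main reaction. We read it as second order in J, from the rise of the reciprocal of cJ per hour:

side-loss constant = 0.0990 L mol⁻¹ h⁻¹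

The rule stops working where this side loss takes more J than the excess over Z, which is 0.800 M. The north-west flask is the hard case: its J stands charged from the start while Z goes in over 3.20 h. At the start of its feed the two rates compare thus:

side loss = 0.396 M h⁻¹, feed of Z = 0.375 M h⁻¹

The two are of like size at that moment, and our constant rests on two scattered readings, so we name no leader; the side loss then falls with the square of cJ. For a pessimistic count, we let the side loss act over the dosing time with no Z taking J:

J lost = 0.776 M, and J lost / excess = 0.970

This count comes out close to the border and carries the scatter of the constant, but the feed lowers cJ further, so we put the north-west flask at the ceiling, with the east flask. The shorter tank stay, 4.0 h, is long beside the zeta run's first reading, but a mixed tank lets some Z out, so we put both tanks just under the ceiling.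

The forecast gives 60% for east, 59.5% for south-west, 59.5% for north-west and 59% for north-east, with best none. On the side loss it says: “This side loss takes only excess J and does not touch L.”

The flask gives 60.0% for east, 59.6% for south-west, 60.0% for north-west and 58.9% for north-east, so best is none.

    J + Z + E → L + E, rate k1*[J]*[Z]*[E]/(1 + ([J]/sat1)) (3.90 M, k = 0.0810 L² mol⁻² s⁻¹)
    2 J → X (k = 1.30 × 10⁻⁵ L mol⁻¹ s⁻¹)

The east flask stands at the ceiling 60.0% because of the consumption of Z: the same flask with that consumption taken away reaches 99.6%. The north-east tank, still holding cZ = 0.0213 M, sits 1.1 percentage points under the ceiling. Carried to the beta run, the ceiling is 42.9%, and that run, without the scatter, stands at 42.9% at the time of its last reading.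

The earlier runs and the new flask come from a simulation for substances that don't exist; the scatter is artificial.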